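The flask was to be read at 2.0 d, and this is what I had before me.

| flask | Q | G | temperature | remark | time |
|---|---|---|---|---|---|
| alpha | 0.050 M | 0.040 M | 60 °C | the very flask that is asked about, followed so far |  |
| delta | 0.050 M | 0.040 M | 55 °C | run made earlier |  |
| flask | 0.050 M | 0.0400 M | 60 °C |  | 2.0 d |

| alpha: time / h | alpha: D / % | delta: time / h | delta: D / % |
|---|---|---|---|
| 2.50 | 5 | 2.50 | 0 |
| 8.00 | 22 | 8.00 | 11 |
| 15.0 | 30 | 15.0 | 25 |
| 20.0 | 34 | 20.0 | 27 |
| 30.0 | 31 | 30.0 | 37 |
| 40.0 | 33 | 40.0 | 35 |
| 50.0 | 30 | 50.0 | 34 |

(standard deviation of a reading: 1.5 percentage points)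

- Q is a solid; its amount is given per volume of the solution
- removed D is counted in
- what was read earlier has a scatter of 1.5 percentage points, one standard deviation
- at the start none of Q is in solution
- additions bring no volume worth counting

- Saturday's: at 2.0 d add G, 50.0% of the amount charged, then wait 25 h
- Monday's: change nothing and wait 25 h more
- Thursday's: at 2.0 d raise the temperature by 25 K, then wait 25 h
- Wednesday's: at 2.0 d take out 90% of the D then present, then wait 25 h

- D, in percent of the Q first charged, at 2.0 d
- what to do for the largest gain in D; "none" if nothing gains more than 2 percentage points (Saturday's / Monday's / Thursday's / Wednesday's / none)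
- D present, with what was taken out counted in, in percent of the Q first charged, after Saturday's
- D present, with what was taken out counted in, in percent of the Q first charged, after Wednesday's

That time lay later than 20.0 h, from which D no longer rose in the alpha run, this same flask followed so far. I therefore read "now" off the plateau, whose mean from there on was 32.0%.

Then I counted turnovers. G was the limiting reagent, since cG at 0.0400 M was less than cQ at 0.050 M. Two extreme flasks can be done in the head. If each G used made one D, D would stop at 80.0% of the Q charged; if G were lost to something else before making anything, D would stay at nothing. The alpha plateau stood between them, lower than the first, so I took 0.400 as the turnover yield, the D made per G used. This assumed that no G remained on the plateau, which readings of D could not show.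

On that count, Saturday's 0.0200 M of fresh G should add 16 percentage points, giving 48.0%. Monday's and Wednesday's bring no fresh G, so I expected nothing from them. Nor did I expect anything from heat, as the cooler delta run levelled at 35.3%, higher than the alpha plateau.

The forecast gave 32% now and chose Saturday's, with 47% after it, just under my figure, and 32% after Wednesday's. Its words were “Saturday's is the robust choice”.

The flask gave 30.4% now, and Saturday's was best, reaching 49.6%, a gain of 19 points; Wednesday's ended at 30.4%.

    G + L → D (k = 30.0 M⁻¹ h⁻¹, Ea = 69.0 kJ mol⁻¹)
    Q ⇌ X, rate k2*(cs2 - [X]) while solid is left; crystals form when [X] > cs2 (solubility = 30.0 mM, k = 0.610 h⁻¹)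
    G → J (k = 0.110 h⁻¹, Ea = 110 kJ mol⁻¹)
    X ⇌ L + E (K = 0.00400 M, k = 0.100 h⁻¹, Ea = 110 kJ mol⁻¹, ΔH = −36.0 kJ mol⁻¹)
    (constants at 60 °C)

In this flask G stood at 0% of its charge at 48.0 h, and 30.4% of D makes the turnover yield 0.379. Saturday's brought 0.480 of D per G added, more than the first charge of G had yielded. A neighbouring repeat at 35 °C kept 71% of its G at 48.0 h, so it had used 0.0117 M. My yield of 0.400, read at 60 °C and carried over unchanged, turns that into 9.36% of the Q charged. That flask held 9.00% of D.

(The earlier runs and the new flask were generated by integration with made-up constants.)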